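5 questions are put to 4 flasks that differ in what is fed, and how slowly.

    second nucleophile + intermediate → other capture product (k1 = 10400 M⁻¹ h⁻¹)
    substrate + target → side product (k2 = 40.3 M⁻¹ h⁻¹)
    first nucleophile + intermediate → target (k3 = 4590 M⁻¹ h⁻¹)
    substrate → intermediate (k4 = 1.17 h⁻¹)

| setting | Friday's | Monday's | Saturday's | Tuesday's |
|---|---|---|---|---|
| substrate | 10 mM | 10 mM (fed, over 6.0 h) | 10 mM (fed, over 25 h) | 10 mM |
| first nucleophile | 9.50 mM | 9.50 mM | 9.50 mM | 9.50 mM |
| second nucleophile | 9.50 mM (fed, over 25 h) | 9.50 mM | 9.50 mM | 9.50 mM |
| time | 30 h | 30 h | 30 h | 30 h |
| remark | all else is in the flask from the start; the feed brings no volume worth counting | all else is in the flask from the start; the feed brings no volume worth counting | all else is in the flask from the start; the feed brings no volume worth counting | everything together at the start |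

- percent here means substrate units held: one side product counts as two
- run time (Friday's): 30 h

1. which flask leads in amount of target, in percent of the substrate charged ("all alike" within 1.5 percentage points) (Friday's / Monday's / Saturday's / Tuesday's / all alike)
2. how much target is there at the end, in percent of the substrate charged: Friday's
3. how much target is there at the end, in percent of the substrate charged: Monday's
4. how much target is there at the end, in percent of the substrate charged: Saturday's
5. how much target is there at the end, in percent of the substrate charged: Tuesday's

**Two clocks.** Substrate opens to the intermediate by a first-order step with a lifetime of 0.855 h. In Friday's flask, the second nucleophile arrives over 25 h, which is 29 times longer. The intermediate is caught by either nucleophile, and the second catches 2.27 times faster at equal concentration, your selectivity factor. So you must ask how much second nucleophile the intermediate meets.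

**The leak.** Averaged over substrate's decay, Friday's intermediate meets what is fed in one lifetime, a c(second nucleophile) of 0.325 mM. Freeze c(first nucleophile) at its charge of 9.50 mM, a rough step, since capture consumes it. Capture by the second nucleophile then runs at 0.0775 of capture by the first. Call this ratio of capture rates the leak. With equal charges, it is the selectivity factor divided by the ratio of the two times. My reckoned share of Friday's intermediate going to target is therefore 92.8%. In the other flasks, with both nucleophiles present from the start, the charges give a starting share of 30.6%, and I carry those no further.

**Side loss.** In Friday's flask, target formed midway meets about 5.00 mM of substrate for one lifetime, so the side step takes a fraction 0.172 of it. Each such event spends one target and one substrate. That balance gives me 69.7% of target for Friday's.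

**The forecast.** It names Friday's as leader, starting from “Holding back the faster second nucleophile”. It gives 59% for Friday's, 29% for Monday's, 28% for Saturday's and 30% for Tuesday's. My Friday's figure stands above its 59%.

**The outcome.** The simulation puts Friday's first with 70.1%, against 29.7%, 29.7% and 29.7% for Monday's, Saturday's and Tuesday's. A neighbour of Friday's with 24 mM of second nucleophile has a leak of 0.196, larger than Friday's 0.0775. Its reckoned share is 83.6%, and the same balance gives 63.5%. That neighbour ended with 63.9% of target and 21.8% of side product.

The numbers of this flask come from no measurement.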